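**Plan**

- Cuts, last bond first: (a) the CH2 bridge between C-5 of the central benzene ring and C-6 of the acetylfilicinic ring; (b) the bond from the other bridge CH2 to C-6 of the butyrylfilicinic ring; (c) on the central ring, the aryl–C(=O) bond at C-1 and the adjacent aryl–O bond at C-2, both to butyric acid.
- Enabling feature: in the central benzene ring the butanoyl-bearing C-1 and the hydroxyl-bearing C-2 are neighbours, with an oxygen on C-6 beside the former and the bridge CH2 on C-3 beside the latter. This is the pattern an oxygen-polarised aryne leaves after inserting into a carboxylic acid C–O bond.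
- Forward: 3,5-bis(benzyloxy)phenol is formylated, brominated and converted into a 2-silylaryl triflate carrying one methoxymethyl arm; its aryne takes up butyric acid. No ring is formed in the route: the benzene ring is bought and the two filicinic rings come from acylphloroglucinols by dearomatising gem-dimethylation.
- Chain joining: the methoxymethyl arm alkylates butyrylfilicinic acid, the benzyl ethers are removed, and the single remaining ring C–H is linked through a Mannich-derived CH2 to acetylfilicinic acid. The two different outer units therefore enter one at a time at defined carbons.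
- Stereochemistry: the target has no stereocentre and no double-bond geometry to set.

Key step: step 8

Remark: the filicinic rings are written throughout in the enol tautomer of the target SMILES; benzyl replaces methyl on the ring oxygens so that the last deprotection is a hydrogenolysis, and the second bridge position is kept as C–H until the end so that the two arms cannot be confused.

**Step 1**
Reactants: 1 3,5-bis(benzyloxy)phenol
Product: 2 4,6-bis(benzyloxy)-2-hydroxybenzaldehyde
Conditions: MgCl2, Et3N, (CH2O)n, MeCN, reflux; 1 M HCl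
Reagents that add atoms: paraformaldehyde (formaldehyde unit), C=O
Why: Magnesium phenoxide-directed ortho-formylation (Casnati–Skattebøl reaction) delivers formaldehyde only beside the phenol oxygen, and the two ortho carbons of 1 are equivalent, so a single salicylaldehyde should result.

**Step 2**
Reactants: 2 4,6-bis(benzyloxy)-2-hydroxybenzaldehyde
Product: 3 4,6-bis(benzyloxy)-3-bromo-2-hydroxybenzaldehyde
Conditions: NBS (1.0 equiv), i-Pr2NH (10 mol %), CH2Cl2, 0 °C
Reagents that add atoms: N-bromosuccinimide, O=C1CCC(=O)N1Br
Why: Electrophilic aromatic bromination should go to the carbon beside the free hydroxyl, as the known 3-halogenation of 2-hydroxy-4,6-dialkoxyaryl carbonyl compounds does, helped by amine-mediated ortho delivery and by the two benzyloxy groups that shield the only other open carbon.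

**Step 3**
Reactants: 3 4,6-bis(benzyloxy)-3-bromo-2-hydroxybenzaldehyde
Product: 4 2-(allyloxy)-4,6-bis(benzyloxy)-3-bromobenzaldehyde
Conditions: allyl bromide, K2CO3, DMF, 50 °C
Reagents that add atoms: allyl bromide, C=CCBr
Why: Williamson etherification masks the phenol so that the benzylic alcohol made next can be methylated alone; allyl is chosen because it comes off later under neutral conditions that spare the bromide and the benzylic ether.

**Step 4**
Reactants: 4 2-(allyloxy)-4,6-bis(benzyloxy)-3-bromobenzaldehyde
Product: 5 [2-(allyloxy)-4,6-bis(benzyloxy)-3-bromophenyl]methanol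
Conditions: NaBH4, MeOH/THF, 0 °C
Reagents that add atoms: none
Why: Hydride reduction of the aldehyde by NaBH4; the aryl bromide and the allyl and benzyl ethers are inert to it.

**Step 5**
Reactants: 5 [2-(allyloxy)-4,6-bis(benzyloxy)-3-bromophenyl]methanol
Product: 6 1-(allyloxy)-3,5-bis(benzyloxy)-2-bromo-6-(methoxymethyl)benzene
Conditions: NaH, MeI, THF, 0 °C to rt
Reagents that add atoms: iodomethane, CI
Why: Williamson etherification of the primary benzylic alkoxide, the only acidic site left in the molecule.

**Step 6**
Reactants: 6 1-(allyloxy)-3,5-bis(benzyloxy)-2-bromo-6-(methoxymethyl)benzene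
Product: 7 3,5-bis(benzyloxy)-2-bromo-6-(methoxymethyl)phenol
Conditions: Pd(PPh3)4 (3 mol %), morpholine, THF, rt
Reagents that add atoms: none
Why: Tsuji–Trost deallylation: zerovalent palladium ionises the allyl aryl ether to a π-allyl complex that morpholine captures, while the hindered, electron-rich aryl bromide should not undergo oxidative addition at room temperature.

**Step 7**
Reactants: 7 3,5-bis(benzyloxy)-2-bromo-6-(methoxymethyl)phenol
Product: 10 3,5-bis(benzyloxy)-2-(methoxymethyl)-6-(trimethylsilyl)phenyl trifluoromethanesulfonate, via aryl trimethylsilyl ether 8 (not isolated), via lithium 2-silylphenoxide 9 (not isolated)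
Conditions: HMDS, THF, 65 °C, evaporate; n-BuLi, THF, −78 °C; Tf2O, −78 °C
Reagents that add atoms: hexamethyldisilazane, C[Si](C)(C)N[Si](C)(C)C; trifluoromethanesulfonic anhydride, O=S(=O)(OS(=O)(=O)C(F)(F)F)C(F)(F)F
Why: O-Silylation, bromine–lithium exchange, 1,3-silyl shift from oxygen to carbon (retro-Brook rearrangement) and O-triflation of the resulting phenoxide are the standard one-flask entry to 2-(trimethylsilyl)aryl triflates, and exchange at −78 °C outruns deprotonation of the benzyl ethers or of the ring hydrogen.

**Step 8**
Reactants: 10 3,5-bis(benzyloxy)-2-(methoxymethyl)-6-(trimethylsilyl)phenyl trifluoromethanesulfonate; 11 butyric acid (1.2 equiv)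
Product: 13 1-[4,6-bis(benzyloxy)-2-hydroxy-3-(methoxymethyl)phenyl]butan-1-one, via aryne 12 (not isolated)
Conditions: CsF (4 equiv), THF, 125 °C, sealed tube
Reagents that add atoms: none
Why: Fluoride attacks silicon and triflate leaves to give aryne 12; butanoate oxygen adds to the aryne carbon beside the methoxymethyl group, and the aryl anion formed beside the benzyloxy group attacks the ester carbonyl through a four-membered alkoxide that opens to the ortho-hydroxyaryl ketone. The closest known reaction is the CsF-mediated insertion of arynes from 2-(trimethylsilyl)aryl triflates into the C–O bond of carboxylic acids in hot THF. No lasting ring is closed (the four-membered ring is transient) and no stereocentre is formed. The selectivity needed is regiochemical: the benzyloxy group next to one aryne carbon distorts the triple bond and stabilises negative charge beside it, so the nucleophile enters at the remote carbon, as with 3-alkoxybenzynes. Because no Lewis acid is present, the benzylic methyl ether and the benzyl ethers should survive, which a Friedel–Crafts acylation or a Fries rearrangement on this ring would not allow.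

**Step 9**
Reactants: 14 phloroglucinol
Product: 15 1-(2,4,6-trihydroxyphenyl)butan-1-one
Conditions: butanoyl chloride, AlCl3, PhNO2/CH2Cl2, rt to 50 °C
Reagents that add atoms: butanoyl chloride, CCCC(Cl)=O
Why: Friedel–Crafts acylation of the symmetric, highly nucleophilic arene; the first acyl group deactivates the ring enough to stop at monoacylation.

**Step 10**
Reactants: 15 1-(2,4,6-trihydroxyphenyl)butan-1-one
Product: 16 2-butanoyl-3,5-dihydroxy-4,4-dimethylcyclohexa-2,5-dien-1-one (butyrylfilicinic acid)
Conditions: NaOMe, MeI (2.2 equiv), MeOH, 0 °C to rt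
Reagents that add atoms: iodomethane, CI
Why: Base-mediated dearomatising C-methylation puts two methyl groups on the same ring carbon to give the enolised 4,4-dimethyl trione, a known outcome for acylphloroglucinols that has to be separated from lower and higher methylation products.

**Step 11**
Reactants: 13 1-[4,6-bis(benzyloxy)-2-hydroxy-3-(methoxymethyl)phenyl]butan-1-one; 16 butyrylfilicinic acid (1.3 equiv)
Product: 17 2-butanoyl-6-{[4,6-bis(benzyloxy)-3-butanoyl-2-hydroxyphenyl]methyl}-3,5-dihydroxy-4,4-dimethylcyclohexa-2,5-dien-1-one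
Conditions: TsOH·H2O (10 mol %), CH2Cl2, 4 Å MS, rt
Reagents that add atoms: none
Why: Brønsted acid-catalysed SN1 benzylation of a cyclic 1,3-dicarbonyl compound: methanol leaves from the protonated ether to give a benzylic cation (protonated ortho-quinone methide) stabilised by three ring oxygens, the only C–H carbon of enolised 16 captures it with C-alkylation as the thermodynamic outcome, and the benzyl aryl ethers tolerate catalytic acid.

**Step 12**
Reactants: 17 the bis(benzyl ether) from step 11
Product: 18 2-butanoyl-6-[(3-butanoyl-2,4,6-trihydroxyphenyl)methyl]-3,5-dihydroxy-4,4-dimethylcyclohexa-2,5-dien-1-one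
Conditions: H2 (1 atm), Pd/C, EtOAc/MeOH, rt
Reagents that add atoms: none
Why: Hydrogenolysis of benzyl aryl ethers over palladium on carbon, under which the chelated aryl ketone and the enolised triketone should not be reduced; it is done only after the arm has been used, so the free triphenol never carries an ionisable benzylic ether.

**Step 13**
Reactants: 19 1-(2,4,6-trihydroxyphenyl)ethan-1-one
Product: 20 2-acetyl-3,5-dihydroxy-4,4-dimethylcyclohexa-2,5-dien-1-one (acetylfilicinic acid)
Conditions: NaOMe, MeI (2.2 equiv), MeOH, 0 °C to rt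
Reagents that add atoms: iodomethane, CI
Why: The same dearomatising geminal C-methylation of an acylphloroglucinol as in step 10.

**Step 14**
Reactants: 18 the triphenol from step 12; 20 acetylfilicinic acid (1.2 equiv)
Product: 22 filixic acid ABB (the target: 18 with its free ring carbon joined through CH2 to C-6 of 20), via Mannich base 21 (not isolated)
Conditions: Me2N=CH2 I (Eschenmoser's salt, 1.0 equiv), MeCN, 0 °C to rt; then 20, NaOAc, 60 °C
Reagents that add atoms: Eschenmoser's salt (N,N-dimethylmethylideneammonium iodide), C=[N+](C)C.[I-]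
Why: Phenol Mannich reaction at the only unsubstituted ring carbon, then loss of dimethylamine to an ortho-quinone methide and Michael addition of C-6 of 20, the classical one-carbon linking of phloroglucinol and filicinic acid units, made selective here because each partner has a single reactive carbon.

**Compound list**

1 | 3,5-bis(benzyloxy)phenol | Oc1cc(OCc2ccccc2)cc(OCc2ccccc2)c1 | starting material
2 | 4,6-bis(benzyloxy)-2-hydroxybenzaldehyde | O=Cc1c(O)cc(OCc2ccccc2)cc1OCc1ccccc1 | intermediate
3 | 4,6-bis(benzyloxy)-3-bromo-2-hydroxybenzaldehyde | O=Cc1c(O)c(Br)c(OCc2ccccc2)cc1OCc1ccccc1 | intermediate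
4 | 2-(allyloxy)-4,6-bis(benzyloxy)-3-bromobenzaldehyde | O=Cc1c(OCC=C)c(Br)c(OCc2ccccc2)cc1OCc1ccccc1 | intermediate
5 | [2-(allyloxy)-4,6-bis(benzyloxy)-3-bromophenyl]methanol | OCc1c(OCC=C)c(Br)c(OCc2ccccc2)cc1OCc1ccccc1 | intermediate
6 | 1-(allyloxy)-3,5-bis(benzyloxy)-2-bromo-6-(methoxymethyl)benzene | COCc1c(OCC=C)c(Br)c(OCc2ccccc2)cc1OCc1ccccc1 | intermediate
7 | 3,5-bis(benzyloxy)-2-bromo-6-(methoxymethyl)phenol | COCc1c(O)c(Br)c(OCc2ccccc2)cc1OCc1ccccc1 | intermediate
8 | [3,5-bis(benzyloxy)-2-bromo-6-(methoxymethyl)phenoxy]trimethylsilane (formed in the flask, not isolated) | COCc1c(O[Si](C)(C)C)c(Br)c(OCc2ccccc2)cc1OCc1ccccc1 | intermediate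
9 | lithium 3,5-bis(benzyloxy)-2-(methoxymethyl)-6-(trimethylsilyl)phenoxide (formed in the flask, not isolated) | [Li+].COCc1c([O-])c([Si](C)(C)C)c(OCc2ccccc2)cc1OCc1ccccc1 | intermediate
10 | 3,5-bis(benzyloxy)-2-(methoxymethyl)-6-(trimethylsilyl)phenyl trifluoromethanesulfonate | COCc1c(OS(=O)(=O)C(F)(F)F)c([Si](C)(C)C)c(OCc2ccccc2)cc1OCc1ccccc1 | intermediate
11 | butyric acid | CCCC(=O)O | starting material
12 | 4,6-bis(benzyloxy)-3-(methoxymethyl)benzyne (1,2-didehydrobenzene; formed in the flask, not isolated) | COCC1=C(OCc2ccccc2)C=C(OCc2ccccc2)C#C1 | intermediate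
13 | 1-[4,6-bis(benzyloxy)-2-hydroxy-3-(methoxymethyl)phenyl]butan-1-one | CCCC(=O)c1c(O)c(COC)c(OCc2ccccc2)cc1OCc1ccccc1 | intermediate
14 | phloroglucinol (benzene-1,3,5-triol) | Oc1cc(O)cc(O)c1 | starting material
15 | 1-(2,4,6-trihydroxyphenyl)butan-1-one | CCCC(=O)c1c(O)cc(O)cc1O | intermediate
16 | 2-butanoyl-3,5-dihydroxy-4,4-dimethylcyclohexa-2,5-dien-1-one (butyrylfilicinic acid) | CCCC(=O)C1=C(O)C(C)(C)C(O)=CC1=O | intermediate
17 | 2-butanoyl-6-{[4,6-bis(benzyloxy)-3-butanoyl-2-hydroxyphenyl]methyl}-3,5-dihydroxy-4,4-dimethylcyclohexa-2,5-dien-1-one | CCCC(=O)C1=C(O)C(C)(C)C(O)=C(Cc2c(O)c(C(=O)CCC)c(OCc3ccccc3)cc2OCc2ccccc2)C1=O | intermediate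
18 | 2-butanoyl-6-[(3-butanoyl-2,4,6-trihydroxyphenyl)methyl]-3,5-dihydroxy-4,4-dimethylcyclohexa-2,5-dien-1-one | CCCC(=O)C1=C(O)C(C)(C)C(O)=C(Cc2c(O)cc(O)c(C(=O)CCC)c2O)C1=O | intermediate
19 | 1-(2,4,6-trihydroxyphenyl)ethan-1-one | CC(=O)c1c(O)cc(O)cc1O | starting material
20 | 2-acetyl-3,5-dihydroxy-4,4-dimethylcyclohexa-2,5-dien-1-one (acetylfilicinic acid) | CC(=O)C1=C(O)C(C)(C)C(O)=CC1=O | intermediate
21 | 2-butanoyl-6-({3-butanoyl-5-[(dimethylamino)methyl]-2,4,6-trihydroxyphenyl}methyl)-3,5-dihydroxy-4,4-dimethylcyclohexa-2,5-dien-1-one (formed in the flask, not isolated) | CCCC(=O)C1=C(O)C(C)(C)C(O)=C(Cc2c(O)c(CN(C)C)c(O)c(C(=O)CCC)c2O)C1=O | intermediate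
22 | filixic acid ABB: 1-(2,4,6-trihydroxyphenyl)butan-1-one whose ring C-3 is joined through CH2 to C-6 of butyrylfilicinic acid and whose ring C-5 is joined through CH2 to C-6 of acetylfilicinic acid | CCCC(=O)C1=C(O)C(C)(C)C(O)=C(Cc2c(O)c(CC3=C(O)C(C)(C)C(O)=C(C(C)=O)C3=O)c(O)c(C(=O)CCC)c2O)C1=O | target

**Step count**

Total: 14 steps. Longest linear sequence: 11 steps (steps 1–8, 11, 12, 14).

**Steps most likely to fail**

1. Step 8. The aryl anion may be protonated by hydrogen fluoride or bifluoride before it reaches the ester carbonyl, so that the sequence stops at O-arylation. Butanoate may also enter at the wrong aryne carbon because the electronically preferred one is crowded by the methoxymethyl group, and at 125 °C the new phenoxide may expel methoxide. The fallback sets out from 7 and returns at 13. Phenol 7 is acylated with butanoyl chloride (Et3N, DMAP, CH2Cl2, 0 °C) to 3,5-bis(benzyloxy)-2-bromo-6-(methoxymethyl)phenyl butanoate F1. Treatment of this ester with t-BuLi (2 equiv, THF, −100 °C) should bring about bromine–lithium exchange and a 1,3-shift of the acyl group from oxygen to carbon (anionic Fries rearrangement started by halogen–metal exchange). This gives 13 through the same four-membered acyl transfer, without an aryne and without the regiochemical question.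

2. Step 14. Under amine and heat the bridge already present may open by retro-Michael reaction, letting filicinic units exchange between molecules, and any iminium ion left over would consume 20. The fallback sets out from 18 (with 20) and returns at 22 with the roles of the partners reversed. Acetylfilicinic acid 20 is aminomethylated with Eschenmoser's salt (CH2Cl2, rt) to 2-acetyl-6-[(dimethylamino)methyl]-3,5-dihydroxy-4,4-dimethylcyclohexa-2,5-dien-1-one F2. This Mannich base is added to 18 in acetic acid at room temperature. Loss of dimethylamine gives the 6-methylene triketone, which the single free ring carbon of 18 attacks. The central ring never becomes a quinone methide and no free amine is present at elevated temperature.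

3. Step 2. Bromine may enter between the two benzyloxy groups, or twice. The fallback sets out from 2 and returns at 10, making the outcome independent of the site of the first bromination.
   - Two equivalents of NBS give 4,6-bis(benzyloxy)-3,5-dibromo-2-hydroxybenzaldehyde F3.
   - The operations of steps 3 to 6 then give in turn 2-(allyloxy)-4,6-bis(benzyloxy)-3,5-dibromobenzaldehyde F4, [2-(allyloxy)-4,6-bis(benzyloxy)-3,5-dibromophenyl]methanol F5, 1-(allyloxy)-3,5-bis(benzyloxy)-2,4-dibromo-6-(methoxymethyl)benzene F6 and 3,5-bis(benzyloxy)-2,4-dibromo-6-(methoxymethyl)phenol F7.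
   - Silylation with HMDS gives [3,5-bis(benzyloxy)-2,4-dibromo-6-(methoxymethyl)phenoxy]trimethylsilane F8.
   - Excess t-BuLi (THF, −78 °C) exchanges both bromines. Only the lithium beside the silyloxy group triggers the silyl shift, and the aryllithium between the benzyloxy groups is protonated on quenching with NH4Cl, giving 3,5-bis(benzyloxy)-2-(methoxymethyl)-6-(trimethylsilyl)phenol F9.
   - Triflation (Tf2O, pyridine, CH2Cl2, 0 °C) then gives 10.

**Further compounds**

F1 | step 8 | 3,5-bis(benzyloxy)-2-bromo-6-(methoxymethyl)phenyl butanoate | CCCC(=O)Oc1c(Br)c(OCc2ccccc2)cc(OCc2ccccc2)c1COC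
F2 | step 14 | 2-acetyl-6-[(dimethylamino)methyl]-3,5-dihydroxy-4,4-dimethylcyclohexa-2,5-dien-1-one | CC(=O)C1=C(O)C(C)(C)C(O)=C(CN(C)C)C1=O
F3 | step 2 | 4,6-bis(benzyloxy)-3,5-dibromo-2-hydroxybenzaldehyde | O=Cc1c(O)c(Br)c(OCc2ccccc2)c(Br)c1OCc1ccccc1
F4 | step 2 | 2-(allyloxy)-4,6-bis(benzyloxy)-3,5-dibromobenzaldehyde | O=Cc1c(OCC=C)c(Br)c(OCc2ccccc2)c(Br)c1OCc1ccccc1
F5 | step 2 | [2-(allyloxy)-4,6-bis(benzyloxy)-3,5-dibromophenyl]methanol | OCc1c(OCC=C)c(Br)c(OCc2ccccc2)c(Br)c1OCc1ccccc1
F6 | step 2 | 1-(allyloxy)-3,5-bis(benzyloxy)-2,4-dibromo-6-(methoxymethyl)benzene | COCc1c(OCC=C)c(Br)c(OCc2ccccc2)c(Br)c1OCc1ccccc1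
F7 | step 2 | 3,5-bis(benzyloxy)-2,4-dibromo-6-(methoxymethyl)phenol | COCc1c(O)c(Br)c(OCc2ccccc2)c(Br)c1OCc1ccccc1
F8 | step 2 | [3,5-bis(benzyloxy)-2,4-dibromo-6-(methoxymethyl)phenoxy]trimethylsilane | COCc1c(O[Si](C)(C)C)c(Br)c(OCc2ccccc2)c(Br)c1OCc1ccccc1
F9 | step 2 | 3,5-bis(benzyloxy)-2-(methoxymethyl)-6-(trimethylsilyl)phenol | COCc1c(O)c([Si](C)(C)C)c(OCc2ccccc2)cc1OCc1ccccc1
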